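**Plan**
- Retrosynthesis: the tiglate ester C–O bond is cut first (back to alkannin), then the two ring-fusion bonds C4–C4a and C1–C8a of the naphthoquinone, then the furyl–carbonyl C–C bond of a side-chain ketone.
- Enabling feature: C4a and C8a are adjacent arene carbons, each bonded to a carbonyl carbon (C4, C1) and each flanked on its other side by an oxygen-bearing carbon (C5, C8). That is the pattern of a 3,6-dimethoxybenzyne, and C1–C2–C3–C4 plus one oxygen are a 3-substituted furan.
- Forward: the side chain is joined to the furan (3-furyllithium plus Weinreb amide), ring B comes from 2-bromo-1,4-dimethoxybenzene, and ring A closes in the aryne–furan [4+2] cycloaddition. The oxygen bridge is then opened to the naphthols, which are oxidised to the quinone in the same operation.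
- The methyl ethers are removed oxidatively instead of by Lewis acid: reductive acetylation of ring A, oxidative demethylation of ring B, hydrolysis to alkannin, then selective tigloylation of the side-chain hydroxyl.
- Stereochemistry: the single (S) carbinol centre is set by Corey–Bakshi–Shibata reduction before the cycloaddition and carried through unchanged. The (E) alkene arrives with tiglic acid.

Key step: step 5

Remark: the carbinol carbon of the target carries a CH2–CH=C(CH3)2 group, so the acyl donor for the side chain is 4-methylpent-3-enoic acid; its next higher homologue would place one methylene too many between carbinol and alkene.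
Remark: the free 5,8-dihydroxy-1,4-naphthoquinone core exchanges its two quinoid tautomers by rapid proton transfer, so the compound released in step 10 is the same substance as alkannin drawn with the side chain on the quinone ring.

**Step 1**
Reactants: 1 4-methylpent-3-enoic acid
Product: 3 N-methoxy-N,4-dimethylpent-3-enamide, via 1-(4-methylpent-3-enoyl)imidazole 2 (not isolated)
Conditions: 1,1'-carbonyldiimidazole, CH2Cl2, 0 °C → rt; then MeNH(OMe)·HCl, rt
Reagents that add atoms: N,O-dimethylhydroxylamine hydrochloride, SMILES CNOC.Cl
Why: Amide coupling through the acyl imidazolide, which activates the acid without a base strong enough to move the β,γ-alkene into conjugation.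

**Step 2**
Reactants: 4 3-bromofuran; 3 N-methoxy-N,4-dimethylpent-3-enamide
Product: 6 1-(furan-3-yl)-4-methylpent-3-en-1-one, via 3-furyllithium 5 (not isolated)
Conditions: 4, n-BuLi, THF, −78 °C; then 3, −78 → −40 °C; aq. NH4Cl
Reagents that add atoms: none
Why: Bromine–lithium exchange at −78 °C gives 3-furyllithium without drift to the 2-position, and it adds once to the amide because the chelated tetrahedral adduct persists until the mild quench (Weinreb ketone synthesis), which also keeps the alkene out of conjugation.

**Step 3**
Reactants: 6 1-(furan-3-yl)-4-methylpent-3-en-1-one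
Product: 7 (S)-1-(furan-3-yl)-4-methylpent-3-en-1-ol
Conditions: (R)-Me-CBS oxazaborolidine [(R)-1-methyl-3,3-diphenyltetrahydro-1H,3H-pyrrolo[1,2-c][1,3,2]oxazaborole] (0.2 equiv), catecholborane, toluene, −78 °C
Reagents that add atoms: none
Why: Corey–Bakshi–Shibata reduction, in which the ketone binds the (R)-oxazaborolidine–borane complex with the furyl group as the large substituent so that hydride reaches the face giving the (S)-alcohol, while catecholborane at −78 °C leaves the trisubstituted alkene alone.

**Step 4**
Reactants: 7 (S)-1-(furan-3-yl)-4-methylpent-3-en-1-ol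
Product: 8 (S)-tert-butyl{[1-(furan-3-yl)-4-methylpent-3-en-1-yl]oxy}dimethylsilane
Conditions: TBSCl, imidazole, DMF, rt
Reagents that add atoms: tert-butyldimethylsilyl chloride, SMILES CC(C)(C)[Si](C)(C)Cl
Why: Imidazole-promoted silylation of a secondary alcohol, which removes the only acidic O–H before the amide base of step 5 and does not touch the stereocentre.

**Step 5**
Reactants: 9 2-bromo-1,4-dimethoxybenzene; 8 (S)-tert-butyl{[1-(furan-3-yl)-4-methylpent-3-en-1-yl]oxy}dimethylsilane
Product: 12 2-[(S)-1-(tert-butyldimethylsilyloxy)-4-methylpent-3-enyl]-5,8-dimethoxy-1,4-dihydro-1,4-epoxynaphthalene (both bridgehead diastereomers), via 2-bromo-3,6-dimethoxyphenyllithium 10 (not isolated), via 3,6-dimethoxybenzyne 11 (not isolated)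
Conditions: 9 (2 equiv), lithium 2,2,6,6-tetramethylpiperidide (from 2,2,6,6-tetramethylpiperidine and n-BuLi), THF, −78 °C; then 8 (1 equiv), −78 °C → rt
Reagents that add atoms: none
Why: The piperidide removes the ring hydrogen flanked by bromine and methoxy to give 10, which loses LiBr on warming to form the symmetrical aryne 11; 11 then adds across C2 and C5 of the furan in a concerted suprafacial [4+2] cycloaddition (aryne–furan Diels–Alder reaction), making C4–C4a and C1–C8a together. Ring A closes as a six-membered carbocycle by intermolecular cycloaddition, with the furan oxygen left as the 1,4-bridge. The bridgehead centres C1 and C4 arise without control from the remote carbinol centre, so 12 is expected as two diastereomers; this does not matter because both carbons become sp2 in step 6, and the existing (S) centre is not involved. Both aryne carbons have a methoxy neighbour, so the two orientations of addition give one constitution. The step needs chemoselectivity for the furan diene over the prenyl alkene (ene or [2+2] reaction) and over capture of the aryne by amine or aryllithium: the electron-rich diene traps arynes far faster than an isolated alkene, the hindered piperidide is a poor nucleophile, and forming 10 fully at −78 °C before 8 is added keeps free base away from the aryne and from the furan C–H bonds.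

**Step 6**
Reactants: 12 2-[(S)-1-(tert-butyldimethylsilyloxy)-4-methylpent-3-enyl]-5,8-dimethoxy-1,4-dihydro-1,4-epoxynaphthalene
Product: 15 2-[(S)-1-(tert-butyldimethylsilyloxy)-4-methylpent-3-enyl]-5,8-dimethoxy-1,4-naphthoquinone, via 2-substituted 5,8-dimethoxynaphthalen-1-ol 13 (not isolated), via 3-substituted 5,8-dimethoxynaphthalen-1-ol 14 (not isolated)
Conditions: CF3CO2H (0.1 equiv), CH2Cl2, −20 → 0 °C, argon; Et3N (0.2 equiv), concentrate; then (KSO3)2NO (Fremy's salt), KH2PO4, acetone/H2O, rt
Reagents that add atoms: potassium nitrosodisulfonate, SMILES [K+].[K+].[O]N(S(=O)(=O)[O-])S(=O)(=O)[O-]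
Why: Acid-catalysed isomerisation of a 1,4-epoxy-1,4-dihydronaphthalene followed by Teuber oxidation: protonation of the bridge oxygen and ionisation of the C4–O bond (favoured because the allyl cation then ends on the substituted carbon C2) give the C1-protonated arenium form of naphthol 13, which loses that proton, while any ionisation of the C1–O bond leads in the same way to isomer 14; two nitrosodisulfonate radicals then take each naphthol to the para-quinone (hydrogen abstraction, then coupling through oxygen at the free para carbon), so 13 and 14 converge on 15 without being separated or exposed to air, and the ether-protected ring B and the alkene are left alone.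

**Step 7**
Reactants: 15 2-[(S)-1-(tert-butyldimethylsilyloxy)-4-methylpent-3-enyl]-5,8-dimethoxy-1,4-naphthoquinone
Product: 17 2-[(S)-1-(tert-butyldimethylsilyloxy)-4-methylpent-3-enyl]-5,8-dimethoxynaphthalene-1,4-diyl diacetate, via 5,8-dimethoxynaphthalene-1,4-diol 16 (not isolated)
Conditions: Zn dust, Ac2O, pyridine, 4-(dimethylamino)pyridine (cat.), CH2Cl2, rt
Reagents that add atoms: acetic anhydride, SMILES CC(=O)OC(C)=O
Why: Reductive acetylation, in which zinc reduces the quinone to hydroquinone 16 and the anhydride caps it at once, turning ring A into an oxidation-resistant diacetoxyarene so that ring B is the more electron-rich ring in step 8.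

**Step 8**
Reactants: 17 2-[(S)-1-(tert-butyldimethylsilyloxy)-4-methylpent-3-enyl]-5,8-dimethoxynaphthalene-1,4-diyl diacetate
Product: 18 5,8-diacetoxy-6-[(S)-1-(tert-butyldimethylsilyloxy)-4-methylpent-3-enyl]-1,4-naphthoquinone
Conditions: (NH4)2Ce(NO3)6, MeCN/H2O, 0 °C
Reagents that add atoms: water, SMILES O
Why: Oxidative demethylation by tetravalent cerium, in which single-electron oxidation of the arene and attack of water at the two methoxy-bearing carbons of ring B release methanol and give the ring B quinone, a standard quinone synthesis from 1,4-dimethoxyarenes that should spare the aryl acetates and the prenyl group in a short reaction at 0 °C (partial loss of the silyl group would be harmless, since step 9 removes it).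

**Step 9**
Reactants: 18 5,8-diacetoxy-6-[(S)-1-(tert-butyldimethylsilyloxy)-4-methylpent-3-enyl]-1,4-naphthoquinone
Product: 19 5,8-diacetoxy-6-[(S)-1-hydroxy-4-methylpent-3-enyl]-1,4-naphthoquinone
Conditions: HF (48% aq.), MeCN, 0 °C → rt
Reagents that add atoms: none
Why: Fluoride-driven desilylation of a secondary silyl ether at a stage where the carbinol sits on an electron-poor acylated ring, so the benzylic C–O bond should not ionise and the aryl acetates survive.

**Step 10**
Reactants: 19 5,8-diacetoxy-6-[(S)-1-hydroxy-4-methylpent-3-enyl]-1,4-naphthoquinone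
Product: 20 alkannin [5,8-dihydroxy-2-[(S)-1-hydroxy-4-methylpent-3-enyl]-1,4-naphthoquinone]
Conditions: NaOH (1 M aq.), MeOH/THF, 0 °C, argon; then 1 M HCl to pH 4
Reagents that add atoms: none
Why: Saponification of the two activated aryl acetates gives the naphthazarin dianion, which is protonated on acidification and equilibrates between its quinoid tautomers to alkannin; the carbinol centre has no pathway to epimerise in cold dilute base.

**Step 11**
Reactants: 20 alkannin; 21 tiglic acid [(E)-2-methylbut-2-enoic acid]
Product: 22 (S)-1-(5,8-dihydroxy-1,4-dioxo-1,4-dihydronaphthalen-2-yl)-4-methylpent-3-enyl (E)-2-methylbut-2-enoate (CNP0373203.1)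
Conditions: N,N'-dicyclohexylcarbodiimide, 4-(dimethylamino)pyridine (cat.), CH2Cl2, 0 °C → rt
Reagents that add atoms: none
Why: Steglich esterification, which should acylate only the side-chain alcohol because both phenols are held in strong hydrogen bonds to the quinone carbonyls; the C–O bond at the stereocentre is not broken, so the (S) configuration and the (E) alkene are retained.

**Compound list**
1 | 4-methylpent-3-enoic acid | CC(C)=CCC(=O)O | starting material
2 | 1-(4-methylpent-3-enoyl)imidazole (formed in situ) | CC(C)=CCC(=O)n1ccnc1 | intermediate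
3 | N-methoxy-N,4-dimethylpent-3-enamide | CC(C)=CCC(=O)N(C)OC | intermediate
4 | 3-bromofuran | Brc1ccoc1 | starting material
5 | 3-furyllithium (formed in situ) | [Li]c1ccoc1 | intermediate
6 | 1-(furan-3-yl)-4-methylpent-3-en-1-one | CC(C)=CCC(=O)c1ccoc1 | intermediate
7 | (S)-1-(furan-3-yl)-4-methylpent-3-en-1-ol | O[C@@H](CC=C(C)C)c1ccoc1 | intermediate
8 | (S)-tert-butyl{[1-(furan-3-yl)-4-methylpent-3-en-1-yl]oxy}dimethylsilane | CC(C)(C)[Si](C)(C)O[C@@H](CC=C(C)C)c1ccoc1 | intermediate
9 | 2-bromo-1,4-dimethoxybenzene | COc1ccc(OC)c(Br)c1 | starting material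
10 | 2-bromo-3,6-dimethoxyphenyllithium (formed in situ) | COc1ccc(OC)c(Br)c1[Li] | intermediate
11 | 3,6-dimethoxybenzyne (formed in situ) | COC1=CC=C(OC)C#C1 | intermediate
12 | 2-[(S)-1-(tert-butyldimethylsilyloxy)-4-methylpent-3-enyl]-5,8-dimethoxy-1,4-dihydro-1,4-epoxynaphthalene, both bridgehead diastereomers | CC(C)(C)[Si](C)(C)O[C@@H](CC=C(C)C)C1=CC2OC1c1c(OC)ccc(OC)c12 | intermediate
13 | 2-[(S)-1-(tert-butyldimethylsilyloxy)-4-methylpent-3-enyl]-5,8-dimethoxynaphthalen-1-ol (formed in situ) | CC(C)(C)[Si](C)(C)O[C@@H](CC=C(C)C)c1ccc2c(OC)ccc(OC)c2c1O | intermediate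
14 | 3-[(S)-1-(tert-butyldimethylsilyloxy)-4-methylpent-3-enyl]-5,8-dimethoxynaphthalen-1-ol (formed in situ, regioisomer of 13) | CC(C)(C)[Si](C)(C)O[C@@H](CC=C(C)C)c1cc(O)c2c(OC)ccc(OC)c2c1 | intermediate
15 | 2-[(S)-1-(tert-butyldimethylsilyloxy)-4-methylpent-3-enyl]-5,8-dimethoxy-1,4-naphthoquinone | CC(C)(C)[Si](C)(C)O[C@@H](CC=C(C)C)C1=CC(=O)c2c(OC)ccc(OC)c2C1=O | intermediate
16 | 2-[(S)-1-(tert-butyldimethylsilyloxy)-4-methylpent-3-enyl]-5,8-dimethoxynaphthalene-1,4-diol (formed in situ) | CC(C)(C)[Si](C)(C)O[C@@H](CC=C(C)C)c1cc(O)c2c(OC)ccc(OC)c2c1O | intermediate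
17 | 2-[(S)-1-(tert-butyldimethylsilyloxy)-4-methylpent-3-enyl]-5,8-dimethoxynaphthalene-1,4-diyl diacetate | CC(C)(C)[Si](C)(C)O[C@@H](CC=C(C)C)c1cc(OC(C)=O)c2c(OC)ccc(OC)c2c1OC(C)=O | intermediate
18 | 5,8-diacetoxy-6-[(S)-1-(tert-butyldimethylsilyloxy)-4-methylpent-3-enyl]-1,4-naphthoquinone | CC(C)(C)[Si](C)(C)O[C@@H](CC=C(C)C)c1cc(OC(C)=O)c2C(=O)C=CC(=O)c2c1OC(C)=O | intermediate
19 | 5,8-diacetoxy-6-[(S)-1-hydroxy-4-methylpent-3-enyl]-1,4-naphthoquinone | O[C@@H](CC=C(C)C)c1cc(OC(C)=O)c2C(=O)C=CC(=O)c2c1OC(C)=O | intermediate
20 | alkannin, 5,8-dihydroxy-2-[(S)-1-hydroxy-4-methylpent-3-enyl]-1,4-naphthoquinone | O[C@@H](CC=C(C)C)C1=CC(=O)c2c(O)ccc(O)c2C1=O | intermediate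
21 | tiglic acid, (E)-2-methylbut-2-enoic acid | C/C=C(\C)C(=O)O | starting material
22 | (S)-1-(5,8-dihydroxy-1,4-dioxo-1,4-dihydronaphthalen-2-yl)-4-methylpent-3-enyl (E)-2-methylbut-2-enoate | C/C=C(\C)C(=O)O[C@@H](CC=C(C)C)C1=CC(=O)c2c(O)ccc(O)c2C1=O | target

Total step count: 11
Longest linear sequence: 11 steps (1 → 22); 4, 9 and 21 enter as purchased.

**Steps most likely to fail**

Step 5. The danger is metalation of the furan ring by the amide base or the aryllithium, or capture of the aryne by amine or aryllithium instead of by the diene. The fallback releases the aryne with fluoride instead of base; it sets out from 9 and returns to the route at 12. Lithiation of 9 with lithium 2,2,6,6-tetramethylpiperidide at −78 °C, borylation with B(OMe)3 and oxidation with H2O2 should give 2-bromo-3,6-dimethoxyphenol F1. Hexamethyldisilazane converts it into (2-bromo-3,6-dimethoxyphenoxy)trimethylsilane F2. Treatment with n-BuLi at −78 °C (bromine–lithium exchange with oxygen-to-carbon silyl shift) followed by Tf2O gives 3,6-dimethoxy-2-(trimethylsilyl)phenyl trifluoromethanesulfonate F3. CsF in MeCN at rt in the presence of 8 then liberates the same aryne 11 and should give 12 with no strong base present; the secondary silyl ether is expected to survive.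

Step 6. The danger is acid-promoted ionisation of the benzylic C–O bond of the side chain once the electron-rich naphthols have formed (loss of the silyloxy group or racemisation), or premature desilylation. The fallback replaces the cationic opening by a transition-metal-catalysed isomerisation under neutral conditions; it sets out from 12 and returns at 15. With [RuCl2(CO)3]2 (catalytic) in 1,2-dichloroethane at 60 °C, the bridge is cleaved by insertion of the metal into the allylic C–O bond, followed by β-hydride elimination and tautomerisation, so the naphthols 13 and 14 form with no free acid. The same (KSO3)2NO oxidation then gives 15; no compound outside the list is made (F0).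

Step 7. The danger is expulsion of the benzylic silyloxy group from the transient hydroquinone (quinone methide formation and over-reduction) before acetylation is complete. The fallback drops the detour through ring A reduction and demethylates ring B oxidatively at the quinone stage; it sets out from 15 and returns at 20. Aqueous HF in MeCN should give (S)-2-(1-hydroxy-4-methylpent-3-enyl)-5,8-dimethoxy-1,4-naphthoquinone F4. AgO with 6 M HNO3 in acetone (divalent silver as the oxidant) converts its dimethoxy ring into a second quinone, (S)-2-(1-hydroxy-4-methylpent-3-enyl)naphthalene-1,4,5,8-tetraone F5, which is not isolated but reduced during work-up with aqueous Na2S2O4 to alkannin 20. This shorter path is held in reserve because the strongly oxidising acidic medium is less forgiving toward the prenyl alkene.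

**Further compounds**
F1 | step 5 | 2-bromo-3,6-dimethoxyphenol | COc1ccc(OC)c(Br)c1O
F2 | step 5 | (2-bromo-3,6-dimethoxyphenoxy)trimethylsilane | COc1ccc(OC)c(Br)c1O[Si](C)(C)C
F3 | step 5 | 3,6-dimethoxy-2-(trimethylsilyl)phenyl trifluoromethanesulfonate | COc1ccc(OC)c([Si](C)(C)C)c1OS(=O)(=O)C(F)(F)F
F0 | step 6 | none | none
F4 | step 7 | (S)-2-(1-hydroxy-4-methylpent-3-enyl)-5,8-dimethoxy-1,4-naphthoquinone | O[C@@H](CC=C(C)C)C1=CC(=O)c2c(OC)ccc(OC)c2C1=O
F5 | step 7 | (S)-2-(1-hydroxy-4-methylpent-3-enyl)naphthalene-1,4,5,8-tetraone | O[C@@H](CC=C(C)C)C1=CC(=O)C2=C(C1=O)C(=O)C=CC2=O
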